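**Retrosynthetic overview**
- Target ⇒ chromanetriol + 3-phenylpropanenitrile: the C8–acyl bond is made last by Houben–Hoesch acylation at the only free ring carbon.
- Chromanetriol ⇒ (3S,4S)-epoxychroman carbaldehyde bis-benzyl ether: one hydrogenolysis opens the epoxide at C4, removes both benzyl groups and turns CHO into the C6 methyl.
- Epoxychroman ⇒ aryl 1,1-dimethylpropargyl ether: in one pot the pyran ring closes first (propargyl Claisen/oxa-6π) and the oxirane second (Jacobsen epoxidation, sets C3). Both benzene rings are bought.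
- Propargyl ether ⇒ 2,4,6-trihydroxybenzaldehyde: the formyl group makes the para-OH uniquely reactive, which decides which oxygen becomes the pyran oxygen, and it is the latent methyl.

Assumption: chroman numbering is used (O1, C2 gem-dimethyl, C3 carbinol, C8 acyl); the stereocentre in the given SMILES is (S) at C3 (C-5'' of the trivial name).

**Step 1**
Reactants: 1 2,4,6-trihydroxybenzaldehyde; 2 3-chloro-3-methylbut-1-yne; 3 benzyl bromide
Product: 5 2,6-bis(benzyloxy)-4-[(2-methylbut-3-yn-2-yl)oxy]benzaldehyde, via para-propargyl ether 4 (not isolated)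
Conditions: K2CO3 (1.1 equiv), KI, CuI (cat.), DMF, 50 °C; then BnBr, K2CO3, 70 °C
Reagents that add atoms: 3-chloro-3-methylbut-1-yne (2) CC(C)(Cl)C#C; benzyl bromide (3) BrCc1ccccc1
Why: Copper-assisted O-propargylation of the phenoxide by the tertiary propargylic chloride goes to the 4-OH, the most acidic phenol (vinylogous acid) and the only one not hydrogen-bonded to the aldehyde, which fixes the later pyran oxygen para to the latent methyl; the two chelated OH groups are then capped by Williamson benzylation in the same flask, and no stereocentre is formed.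

**Step 2**
Reactants: 5 2,6-bis(benzyloxy)-4-[(2-methylbut-3-yn-2-yl)oxy]benzaldehyde
Product: 7 (1aS,7bS)-5,7-bis(benzyloxy)-2,2-dimethyl-1a,7b-dihydro-2H-oxireno[2,3-c]chromene-6-carbaldehyde, via chromene 6 (not isolated)
Conditions: PhCl, 130 °C; then (S,S)-Jacobsen Mn(salen)Cl (5 mol%), 4-phenylpyridine N-oxide (cat.), aq. NaOCl (pH 11.3), 0 °C
Reagents that add atoms: sodium hypochlorite [Na+].[O-]Cl
Why: Aromatic propargyl Claisen rearrangement, 1,5-H shift and oxa-6π electrocyclisation close the pyran ring onto either of the two equivalent ortho carbons, and Jacobsen–Katsuki epoxidation of the resulting cis-disubstituted 2,2-dimethylchromene (the standard high-ee substrate class) with the (S,S)-catalyst then closes the oxirane from one enantioface, so two rings and the C3 stereocentre (3S, with 4S, chroman numbering) are made in one operation.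

**Step 3**
Reactants: 7 (1aS,7bS)-5,7-bis(benzyloxy)-2,2-dimethyl-1a,7b-dihydro-2H-oxireno[2,3-c]chromene-6-carbaldehyde
Product: 8 (3S)-2,2,6-trimethyl-3,4-dihydro-2H-chromene-3,5,7-triol
Conditions: H2 (4 bar), 10% Pd/C, EtOAc–EtOH (1% AcOH), rt
Reagents that add atoms: none
Why: Heterogeneous hydrogenolysis cleaves only benzylic C–O bonds, namely the C4–O bond of the epoxide (C3–O is untouched, so C3 stays S), both benzyl ethers and, via the o,o'-dihydroxybenzyl alcohol, the formyl oxygen, which leaves the C6 methyl.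

**Step 4**
Reactants: 8 (3S)-2,2,6-trimethyl-3,4-dihydro-2H-chromene-3,5,7-triol; 9 3-phenylpropanenitrile
Product: 11 1-[(3S)-3,5,7-trihydroxy-2,2,6-trimethyl-3,4-dihydro-2H-chromen-8-yl]-3-phenylpropan-1-one, via ketiminium chloride 10 (not isolated)
Conditions: ZnCl2, HCl (g), Et2O, 0 °C; then H2O, 90 °C
Reagents that add atoms: 3-phenylpropanenitrile (9) N#CCCc1ccccc1; water O
Why: Houben–Hoesch acylation, in which the nitrilium ion attacks C8, the only unsubstituted ring carbon and activated by two ortho and one para oxygen, and the ketiminium salt is hydrolysed to the ketone, while the hindered secondary alcohol and the C3 stereocentre are not involved.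

**Compound list**
1 | 2,4,6-trihydroxybenzaldehyde | O=Cc1c(O)cc(O)cc1O | starting material
2 | 3-chloro-3-methylbut-1-yne | CC(C)(Cl)C#C | starting material
3 | benzyl bromide | BrCc1ccccc1 | starting material
4 | 2,6-dihydroxy-4-[(2-methylbut-3-yn-2-yl)oxy]benzaldehyde | O=Cc1c(O)cc(OC(C)(C)C#C)cc1O | intermediate (not isolated)
5 | 2,6-bis(benzyloxy)-4-[(2-methylbut-3-yn-2-yl)oxy]benzaldehyde | O=Cc1c(OCc2ccccc2)cc(OC(C)(C)C#C)cc1OCc1ccccc1 | intermediate
6 | 5,7-bis(benzyloxy)-2,2-dimethyl-2H-chromene-6-carbaldehyde | O=Cc1c(OCc2ccccc2)cc2OC(C)(C)C=Cc2c1OCc1ccccc1 | intermediate (not isolated)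
7 | (1aS,7bS)-5,7-bis(benzyloxy)-2,2-dimethyl-1a,7b-dihydro-2H-oxireno[2,3-c]chromene-6-carbaldehyde, i.e. the (3S,4S)-3,4-epoxide of 6 | O=Cc1c(OCc2ccccc2)cc2OC(C)(C)[C@H]3O[C@H]3c2c1OCc1ccccc1 | intermediate
8 | (3S)-2,2,6-trimethyl-3,4-dihydro-2H-chromene-3,5,7-triol | Cc1c(O)c2c(cc1O)OC(C)(C)[C@@H](O)C2 | intermediate
9 | 3-phenylpropanenitrile | N#CCCc1ccccc1 | starting material
10 | 1-[(3S)-3,5,7-trihydroxy-2,2,6-trimethyl-3,4-dihydro-2H-chromen-8-yl]-3-phenylpropan-1-iminium chloride | Cc1c(O)c2c(c(C(=[NH2+])CCc3ccccc3)c1O)OC(C)(C)[C@@H](O)C2.[Cl-] | intermediate (not isolated)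
11 | 1-[(3S)-3,5,7-trihydroxy-2,2,6-trimethyl-3,4-dihydro-2H-chromen-8-yl]-3-phenylpropan-1-one | Cc1c(O)c2c(c(C(=O)CCc3ccccc3)c1O)OC(C)(C)[C@@H](O)C2 | target

**Total step count:** 4. **Longest linear sequence:** 4 (fully linear from 1).

**Steps most likely to fail**

Step 2 (one-pot Claisen/electrocyclisation and Jacobsen epoxidation). Bleach may attack the aldehyde or the ring C–H, the 5-benzyloxy group next to C4 may lower the ee, and the electron-rich benzylic epoxide is labile. The fallback sets out from 5 and comes back at 8. Gold(I)-catalysed alkyne oxidation (Me4tBuXPhosAuNTf2, a hindered pyridine N-oxide) gives an α-oxo gold carbene that is trapped by the ortho carbon to give 5,7-bis(benzyloxy)-2,2-dimethyl-3-oxo-3,4-dihydro-2H-chromene-6-carbaldehyde F1. CBS reduction with (R)-Me-CBS and BH3·SMe2 (large CMe2(OAr) against small CH2Ar; a ketoreductase is the alternative) sets C3 and also reduces the aldehyde, giving (3S)-5,7-bis(benzyloxy)-6-(hydroxymethyl)-2,2-dimethyl-3,4-dihydro-2H-chromen-3-ol F2. Hydrogenolysis over Pd/C as in step 3 then gives 8.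

Step 3 (global hydrogenolysis). The aldehyde may stop at the benzylic alcohol, or the epoxide may rearrange to a chromanone on the catalyst before it is reduced. The fallback sets out from 7 and comes back at 8. Ionic hydrogenation with Et3SiH and BF3·OEt2 in CH2Cl2 at −78 °C delivers hydride to the C4 cation and fully deoxygenates the electron-rich aldehyde, giving (3S)-5,7-bis(benzyloxy)-2,2,6-trimethyl-3,4-dihydro-2H-chromen-3-ol F3. Simple debenzylation with H2 and Pd/C then gives 8.

Step 4 (Hoesch acylation beside a free alcohol). Pinner-type imidate formation at the 3-OH or at the phenols may compete, and conversion at the flanked C8 may be low. The fallback sets out from 8 and comes back at 11. Exhaustive O-acylation with 3-phenylpropanoyl chloride and pyridine gives (3S)-2,2,6-trimethyl-3,4-dihydro-2H-chromene-3,5,7-triyl tris(3-phenylpropanoate) F4. A TiCl4-mediated Fries rearrangement moves an aryl ester acyl group to C8, the only open ring carbon, giving (3S)-7-hydroxy-2,2,6-trimethyl-8-(3-phenylpropanoyl)-3,4-dihydro-2H-chromene-3,5-diyl bis(3-phenylpropanoate) F5. Methanolysis of the remaining esters with K2CO3 in MeOH gives 11.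

**Further compounds**
F1 | step 2 | 5,7-bis(benzyloxy)-2,2-dimethyl-3-oxo-3,4-dihydro-2H-chromene-6-carbaldehyde | O=Cc1c(OCc2ccccc2)cc2OC(C)(C)C(=O)Cc2c1OCc1ccccc1
F2 | step 2 | (3S)-5,7-bis(benzyloxy)-6-(hydroxymethyl)-2,2-dimethyl-3,4-dihydro-2H-chromen-3-ol | OCc1c(OCc2ccccc2)cc2OC(C)(C)[C@@H](O)Cc2c1OCc1ccccc1
F3 | step 3 | (3S)-5,7-bis(benzyloxy)-2,2,6-trimethyl-3,4-dihydro-2H-chromen-3-ol | Cc1c(OCc2ccccc2)cc2OC(C)(C)[C@@H](O)Cc2c1OCc1ccccc1
F4 | step 4 | (3S)-2,2,6-trimethyl-3,4-dihydro-2H-chromene-3,5,7-triyl tris(3-phenylpropanoate) | Cc1c(OC(=O)CCc3ccccc3)c2c(cc1OC(=O)CCc1ccccc1)OC(C)(C)[C@@H](OC(=O)CCc1ccccc1)C2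
F5 | step 4 | (3S)-7-hydroxy-2,2,6-trimethyl-8-(3-phenylpropanoyl)-3,4-dihydro-2H-chromene-3,5-diyl bis(3-phenylpropanoate) | Cc1c(OC(=O)CCc3ccccc3)c2c(c(C(=O)CCc3ccccc3)c1O)OC(C)(C)[C@@H](OC(=O)CCc1ccccc1)C2
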